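Numbering the eighteen-carbon backbone from the ester carbon, the ring is C9 (alkene, chain-bearing), C10 (carbinol), C11 (C–Br), C12 (ketone), C13 (alkene, pentenyl-bearing). The route rests on cutting C9=C13 and C10–C11, the two ring bonds in aldol relationship to the C12 ketone. One flask joins a three-carbon ketone piece, (Z)-3-oxonon-6-enoic acid (C11–C13), with a 1,2-dicarbonyl piece, methyl 9,10-dioxodecanoate (C9, C10): decarboxylative aldol addition makes C10–C11, aldol cyclodehydration makes C9=C13, so the ring and both side chains are set at once. Lipase resolution and a trans-selective C11 bromination finish the synthesis.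

Key step: step 6

Assumption: dimethyldioxirane is used as a freshly made acetone solution (from acetone and KHSO5) and counts as a reagent; 1, 5 and 7 are catalogue compounds.

Step 1
Reactants: 1 9-methoxy-9-oxononanoic acid (monomethyl azelate)
Product: 3 methyl 10-diazo-9-oxodecanoate, via acid chloride 2 (not isolated)
Conditions: (COCl)2 (1.2 equiv), DMF (cat.), CH2Cl2, 0 to 20 °C; evaporate; Me3SiCHN2 (2 equiv), THF–MeCN, 0 °C
Reagents that add atoms: oxalyl chloride, O=C(Cl)C(=O)Cl (chlorine only in intermediate 2); (trimethylsilyl)diazomethane, C[Si](C)(C)C=[N+]=[N-]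
Why: Acid chloride formation followed by acylation of (trimethylsilyl)diazomethane should give the diazoketone, because chloride removes the silyl group from the acylated diazonium intermediate and the methyl ester is inert to both reagents.

Step 2
Reactants: 3 methyl 10-diazo-9-oxodecanoate
Product: 4 methyl 9,10-dioxodecanoate
Conditions: dimethyldioxirane (1.1 equiv, acetone solution), 0 to 20 °C; evaporate and use crude
Reagents that add atoms: dimethyldioxirane, CC1(C)OO1
Why: Oxygen-atom transfer from the dioxirane to the diazo carbon with loss of N2 is a neutral oxidation of diazoketones to 2-oxoaldehydes and leaves the ester untouched.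

Step 3
Reactants: 5 (2Z)-pent-2-en-1-ol
Product: 6 (2Z)-1-bromopent-2-ene
Conditions: PBr3 (0.4 equiv), pyridine (cat.), Et2O, −20 to 0 °C
Reagents that add atoms: phosphorus tribromide, BrP(Br)Br
Why: Bromination of a primary allylic alcohol with PBr3 at low temperature proceeds by SN2 displacement of the phosphite ester, so the primary position and the Z alkene should be kept.

Step 4
Reactants: 7 methyl acetoacetate; 6 (2Z)-1-bromopent-2-ene
Product: 8 methyl (6Z)-3-oxonon-6-enoate
Conditions: NaH (1.1 equiv), THF, 0 °C; n-BuLi (1.05 equiv), 0 °C; then 6, 0 to 20 °C; aq. HCl work-up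
Reagents that add atoms: none
Why: γ-Alkylation of the doubly deprotonated acetoacetate takes place at the more reactive terminal carbanion by SN2 attack on the primary allylic bromide, which keeps the Z geometry.

Step 5
Reactants: 8 methyl (6Z)-3-oxonon-6-enoate
Product: 9 (6Z)-3-oxonon-6-enoic acid
Conditions: KOH (1.1 equiv), H2O, 5 to 20 °C, 24 h; then aq. HCl to pH 2 at 0 °C, Et2O extraction, used at once
Reagents that add atoms: potassium hydroxide, [K+].[OH-]
Why: Cold aqueous saponification of the β-keto ester and cold acidification should give the free β-keto acid, which is used immediately because it loses CO2 on warming.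

Step 6
Reactants: 4 methyl 9,10-dioxodecanoate; 9 (6Z)-3-oxonon-6-enoic acid (1.2 equiv)
Product: 12 racemic methyl 8-[5-hydroxy-3-oxo-2-[(2Z)-pent-2-en-1-yl]cyclopent-1-en-1-yl]octanoate, via acyclic hydroxy diketone 10 (not isolated), via cyclic ketol 11 (not isolated)
Conditions: Et3N (0.2 equiv), THF, 0 to 20 °C until CO2 evolution stops; then NaOMe (0.3 equiv), MeOH, 0 °C, same flask; AcOH quench
Reagents that add atoms: none
Why: Catalytic Et3N turns 9 into its carboxylate, whose activated C11 methylene adds to the aldehyde C10 of 4 (far more electrophilic than the C9 ketone) and loses CO2, which forms C10–C11 and gives 10; methoxide then generates the C13 enolate, which adds to the C9 ketone, and E1cB loss of water from ketol 11 forms C9=C13. The closest known reaction type is the decarboxylative aldol addition of 3-oxoalkanoic acids to 2-oxoaldehydes followed by base cyclodehydration to 4-hydroxy-2,3-dialkylcyclopent-2-enones, here telescoped in one flask. The five-membered ring closes by a 5-(enolexo)-exo-trig aldol addition. The C10 carbinol stereocenter arises without control, so 12 is racemic and the enantiomer is selected in step 7; the C9 and C13 centers of 11 disappear on dehydration. The step needs the first bond to start from C11 and not C13, which the carboxyl group secures, and the ring closure to use the C13 enolate and the C9 ketone (not C8 onto C12), which the higher electrophilicity of the α-hydroxy ketone should favour. The chain methyl ester survives because the base is methoxide in methanol.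

Step 7
Reactants: 12 racemic methyl 8-[5-hydroxy-3-oxo-2-[(2Z)-pent-2-en-1-yl]cyclopent-1-en-1-yl]octanoate
Product: 13 methyl 8-[(5S)-5-hydroxy-3-oxo-2-[(2Z)-pent-2-en-1-yl]cyclopent-1-en-1-yl]octanoate
Conditions: immobilised Burkholderia cepacia lipase, vinyl acetate (3 equiv), MTBE, 30 °C, stopped just past half conversion; chromatography
Reagents that add atoms: none
Why: Lipase-catalysed kinetic resolution by irreversible transesterification should acylate the (R)-alcohol (large sp2 C9 side, small C11H2 side, as expected from the empirical rule for secondary alcohols and from the behaviour of the 3-methyl analogues) and leave the (S)-alcohol, whose enantiomeric purity rises as conversion passes one half.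

Step 8
Reactants: 13 methyl 8-[(5S)-5-hydroxy-3-oxo-2-[(2Z)-pent-2-en-1-yl]cyclopent-1-en-1-yl]octanoate
Product: 17 methyl 8-[(4S,5R)-4-bromo-5-hydroxy-3-oxo-2-[(2Z)-pent-2-en-1-yl]cyclopent-1-en-1-yl]octanoate, via trimethylsilyl ether 14 (not isolated), via bis-silyl dienol ether 15 (not isolated), via bromo silyl ether 16 (not isolated)
Conditions: Me3SiCl (2.5 equiv), LiN(SiMe3)2 (1.0 equiv), THF, −40 °C; then −78 °C, LiN(SiMe3)2 (1.05 equiv) added slowly; NBS (1.05 equiv), −78 °C; dilute aq. HCl, THF, 0 °C
Reagents that add atoms: N-bromosuccinimide, O=C1CCC(=O)N1Br; chlorotrimethylsilane, C[Si](C)(C)Cl (silicon only in intermediates 14 to 16)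
Why: Kinetic α′-deprotonation of the O-silylated enone with in situ silylation gives the cross-conjugated silyl dienol ether, whose C11 is brominated by NBS on the face anti to the neighbouring C10 silyloxy group (substrate control, giving the trans arrangement), far faster than the isolated Z alkene reacts, and dilute acid then frees the hydroxyl group.

Compound list
1 | 9-methoxy-9-oxononanoic acid (monomethyl azelate) | COC(=O)CCCCCCCC(=O)O | starting material
2 | methyl 9-chloro-9-oxononanoate | COC(=O)CCCCCCCC(=O)Cl | intermediate (not isolated)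
3 | methyl 10-diazo-9-oxodecanoate | COC(=O)CCCCCCCC(=O)C=[N+]=[N-] | intermediate
4 | methyl 9,10-dioxodecanoate | COC(=O)CCCCCCCC(=O)C=O | intermediate
5 | (2Z)-pent-2-en-1-ol | CC/C=C\CO | starting material
6 | (2Z)-1-bromopent-2-ene | CC/C=C\CBr | intermediate
7 | methyl acetoacetate (methyl 3-oxobutanoate) | CC(=O)CC(=O)OC | starting material
8 | methyl (6Z)-3-oxonon-6-enoate | CC/C=C\CCC(=O)CC(=O)OC | intermediate
9 | (6Z)-3-oxonon-6-enoic acid | CC/C=C\CCC(=O)CC(=O)O | intermediate
10 | racemic methyl (15Z)-10-hydroxy-9,12-dioxooctadec-15-enoate | CC/C=C\CCC(=O)CC(O)C(=O)CCCCCCCC(=O)OC | intermediate (not isolated)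
11 | methyl 8-[1,5-dihydroxy-3-oxo-2-[(2Z)-pent-2-en-1-yl]cyclopentyl]octanoate | CC/C=C\CC1C(=O)CC(O)C1(O)CCCCCCCC(=O)OC | intermediate (not isolated)
12 | racemic methyl 8-[5-hydroxy-3-oxo-2-[(2Z)-pent-2-en-1-yl]cyclopent-1-en-1-yl]octanoate | CC/C=C\CC1=C(CCCCCCCC(=O)OC)C(O)CC1=O | intermediate
13 | methyl 8-[(5S)-5-hydroxy-3-oxo-2-[(2Z)-pent-2-en-1-yl]cyclopent-1-en-1-yl]octanoate | CC/C=C\CC1=C(CCCCCCCC(=O)OC)[C@@H](O)CC1=O | intermediate
14 | methyl 8-[(5S)-3-oxo-2-[(2Z)-pent-2-en-1-yl]-5-[(trimethylsilyl)oxy]cyclopent-1-en-1-yl]octanoate | CC/C=C\CC1=C(CCCCCCCC(=O)OC)[C@@H](O[Si](C)(C)C)CC1=O | intermediate (not isolated)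
15 | methyl 8-[(5S)-2-[(2Z)-pent-2-en-1-yl]-3,5-bis[(trimethylsilyl)oxy]cyclopenta-1,3-dien-1-yl]octanoate | CC/C=C\CC1=C(CCCCCCCC(=O)OC)[C@@H](O[Si](C)(C)C)C=C1O[Si](C)(C)C | intermediate (not isolated)
16 | methyl 8-[(4S,5R)-4-bromo-3-oxo-2-[(2Z)-pent-2-en-1-yl]-5-[(trimethylsilyl)oxy]cyclopent-1-en-1-yl]octanoate | CC/C=C\CC1=C(CCCCCCCC(=O)OC)[C@@H](O[Si](C)(C)C)[C@H](Br)C1=O | intermediate (not isolated)
17 | methyl 8-[(4S,5R)-4-bromo-5-hydroxy-3-oxo-2-[(2Z)-pent-2-en-1-yl]cyclopent-1-en-1-yl]octanoate | CC/C=C\CC1=C(CCCCCCCC(=O)OC)[C@@H](O)[C@H](Br)C1=O | target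

Total step count: 8. Longest linear sequence: 6 steps (steps 3, 4, 5, 6, 7, 8).

Steps most likely to fail

1. Step 6. Decarboxylation of 9 may outrun the aldol addition. The ring may close in the other aldol sense (C8 enolate onto the C12 ketone), or 10 may lose its C10 hydroxyl by β-elimination before closure. The ketoaldehyde may also rearrange under base. Fallback (sets out from 4 and 6, returns at 12): a tandem aldol/intramolecular Wittig annulation, in which phosphorus fixes the olefinating carbon and no strong base is needed. tert-Butyl 4-chloro-3-oxobutanoate and PPh3 (toluene, 60 °C) give [4-(tert-butoxy)-2,4-dioxobutyl]triphenylphosphonium chloride F1, which aqueous Na2CO3 deprotonates to tert-butyl 3-oxo-4-(triphenyl-λ5-phosphanylidene)butanoate F2. Heating F2 with 6 in MeCN alkylates the ylide carbon to [(6Z)-1-(tert-butoxy)-1,3-dioxonon-6-en-4-yl]triphenylphosphonium bromide F3, and aqueous Na2CO3 gives tert-butyl (6Z)-3-oxo-4-(triphenyl-λ5-phosphanylidene)non-6-enoate F4. With 4 and catalytic Et3N in THF the ester-activated methylene of F4 should add to the aldehyde and the ylide should then olefinate the neighbouring ketone, giving tert-butyl 2-hydroxy-3-(8-methoxy-8-oxooctyl)-5-oxo-4-[(2Z)-pent-2-en-1-yl]cyclopent-3-ene-1-carboxylate F5. CF3CO2H in CH2Cl2 then removes the tert-butyl group with loss of CO2 and gives 12.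

2. Step 8. The enolate may expel the C10 oxygen before it is silylated. Excess base may deprotonate C10 of the cyclopentadiene 15 and erode its configuration. The brominating agent may attack the side-chain alkene or show poor facial selectivity, and the bromohydrin may close to an epoxide on work-up. Fallback (sets out from 13, returns at 17): 13 is silylated with tert-butyldimethylsilyl chloride and imidazole in DMF to methyl 8-[(5S)-5-[(tert-butyldimethylsilyl)oxy]-3-oxo-2-[(2Z)-pent-2-en-1-yl]cyclopent-1-en-1-yl]octanoate F6, which is isolated and purified. Exactly one equivalent of LiN(SiMe3)2 with Me3SiCl at −78 °C gives methyl 8-[(5S)-5-[(tert-butyldimethylsilyl)oxy]-2-[(2Z)-pent-2-en-1-yl]-3-[(trimethylsilyl)oxy]cyclopenta-1,3-dien-1-yl]octanoate F7, and NBS at −78 °C gives methyl 8-[(4S,5R)-4-bromo-5-[(tert-butyldimethylsilyl)oxy]-3-oxo-2-[(2Z)-pent-2-en-1-yl]cyclopent-1-en-1-yl]octanoate F8. The bulkier silyl group should shield its face better, and F8 can be purified (a cis epimer separated or equilibrated) before HF·pyridine in THF at 0 °C frees the alcohol to give 17.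

3. Step 7. The enzyme may discriminate poorly between the enantiomers because of the long C9 chain, may acylate slowly, or may transfer acyl groups from the chain ester. Fallback (sets out from 12, returns at 13): preparative chromatography of racemic 12 on a chiral stationary phase (amylose tris(3,5-dimethylphenylcarbamate), supercritical CO2/MeOH) gives 13 directly and makes no new compound.

Further compounds
F1 | step 6 | [4-(tert-butoxy)-2,4-dioxobutyl]triphenylphosphonium chloride | CC(C)(C)OC(=O)CC(=O)C[P+](c1ccccc1)(c1ccccc1)c1ccccc1.[Cl-]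
F2 | step 6 | tert-butyl 3-oxo-4-(triphenyl-λ5-phosphanylidene)butanoate | CC(C)(C)OC(=O)CC(=O)C=P(c1ccccc1)(c1ccccc1)c1ccccc1
F3 | step 6 | [(6Z)-1-(tert-butoxy)-1,3-dioxonon-6-en-4-yl]triphenylphosphonium bromide | CC/C=C\CC(C(=O)CC(=O)OC(C)(C)C)[P+](c1ccccc1)(c1ccccc1)c1ccccc1.[Br-]
F4 | step 6 | tert-butyl (6Z)-3-oxo-4-(triphenyl-λ5-phosphanylidene)non-6-enoate | CC/C=C\CC(C(=O)CC(=O)OC(C)(C)C)=P(c1ccccc1)(c1ccccc1)c1ccccc1
F5 | step 6 | racemic tert-butyl 2-hydroxy-3-(8-methoxy-8-oxooctyl)-5-oxo-4-[(2Z)-pent-2-en-1-yl]cyclopent-3-ene-1-carboxylate | CC/C=C\CC1=C(CCCCCCCC(=O)OC)C(O)C(C(=O)OC(C)(C)C)C1=O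
F6 | step 8 | methyl 8-[(5S)-5-[(tert-butyldimethylsilyl)oxy]-3-oxo-2-[(2Z)-pent-2-en-1-yl]cyclopent-1-en-1-yl]octanoate | CC/C=C\CC1=C(CCCCCCCC(=O)OC)[C@@H](O[Si](C)(C)C(C)(C)C)CC1=O
F7 | step 8 | methyl 8-[(5S)-5-[(tert-butyldimethylsilyl)oxy]-2-[(2Z)-pent-2-en-1-yl]-3-[(trimethylsilyl)oxy]cyclopenta-1,3-dien-1-yl]octanoate | CC/C=C\CC1=C(CCCCCCCC(=O)OC)[C@@H](O[Si](C)(C)C(C)(C)C)C=C1O[Si](C)(C)C
F8 | step 8 | methyl 8-[(4S,5R)-4-bromo-5-[(tert-butyldimethylsilyl)oxy]-3-oxo-2-[(2Z)-pent-2-en-1-yl]cyclopent-1-en-1-yl]octanoate | CC/C=C\CC1=C(CCCCCCCC(=O)OC)[C@@H](O[Si](C)(C)C(C)(C)C)[C@H](Br)C1=O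
F0 | step 7 | none | none
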